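The disconnection is the aryl–oxygen bond of the pyran ring (chromene O1–C8a, which is C4' of isoflavone ring B), formed last by directed C–H oxidation. A Z-configured tertiary allylic alcohol on C3' of ring B guides palladium to the only ortho C–H bond it can reach, C4'–H, because C2' is blocked by its methoxy group. Oxidation and C–O reductive elimination then close the 2,2-dimethyl-2H-pyran ring in one operation, with no prior functionalisation of C4'. The precursor is the complete 7-methoxyisoflavone bearing a (Z)-3-hydroxy-3-methylbut-1-enyl chain at C3', built by Suzuki coupling, Sonogashira coupling and semi-hydrogenation.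

Key step: step 6

Remark: the target has no stereocentre, so the only stereochemical element to control is the Z-alkene of 8; paeonol, (3-bromo-2-methoxyphenyl)boronic acid and 2-methylbut-3-yn-2-ol are taken as purchasable.

Step 1
Reactants: 1 paeonol, 1-(2-hydroxy-4-methoxyphenyl)ethan-1-one
Product: 2 (2E)-3-(dimethylamino)-1-(2-hydroxy-4-methoxyphenyl)prop-2-en-1-one
Conditions: Me2NCH(OMe)2 (1.5 equiv), toluene, 100 °C
Reagents that add atoms: N,N-dimethylformamide dimethyl acetal, COC(OC)N(C)C
Why: Condensation of the acetyl CH3 group with the formamide acetal (enaminone formation) should give the push–pull E-enaminone, with the chelated phenol left free.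

Step 2
Reactants: 2 (2E)-3-(dimethylamino)-1-(2-hydroxy-4-methoxyphenyl)prop-2-en-1-one
Product: 3 3-iodo-7-methoxy-4H-chromen-4-one
Conditions: I2 (1.2 equiv), CHCl3, rt
Reagents that add atoms: iodine, II
Why: Iodine attacks the nucleophilic α-carbon of the enaminone, the phenol adds to the resulting iminium carbon and dimethylamine is expelled, a tandem iodination/oxa-Michael addition–elimination (enaminone iodocyclisation) that should give the 3-iodochromone.

Step 3
Reactants: 3 3-iodo-7-methoxy-4H-chromen-4-one; 4 (3-bromo-2-methoxyphenyl)boronic acid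
Product: 5 3-(3-bromo-2-methoxyphenyl)-7-methoxy-4H-chromen-4-one
Conditions: Pd(PPh3)4 (5 mol %), Na2CO3 (2 equiv), DME/H2O 4:1, 80 °C
Reagents that add atoms: none
Why: Suzuki–Miyaura coupling, in which oxidative addition of zerovalent palladium into the C–I bond of the electron-poor chromone should be far faster than into the hindered ortho-methoxy C–Br bond, so the bromide is kept for step 4.

Step 4
Reactants: 5 3-(3-bromo-2-methoxyphenyl)-7-methoxy-4H-chromen-4-one; 6 2-methylbut-3-yn-2-ol
Product: 7 3-[3-(3-hydroxy-3-methylbut-1-yn-1-yl)-2-methoxyphenyl]-7-methoxy-4H-chromen-4-one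
Conditions: PdCl2(PPh3)2 (5 mol %), CuI (10 mol %), Et3N (3 equiv), DMF, 80 °C
Reagents that add atoms: none
Why: Sonogashira coupling of the aryl bromide with the terminal alkyne, with a tertiary amine as base because it cannot open the chromone ring by conjugate addition.

Step 5
Reactants: 7 3-[3-(3-hydroxy-3-methylbut-1-yn-1-yl)-2-methoxyphenyl]-7-methoxy-4H-chromen-4-one
Product: 8 3-{3-[(1Z)-3-hydroxy-3-methylbut-1-en-1-yl]-2-methoxyphenyl}-7-methoxy-4H-chromen-4-one
Conditions: H2 (1 atm), Pd on CaCO3 poisoned with Pb(OAc)2, quinoline, EtOAc, rt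
Reagents that add atoms: none
Why: Lindlar-type semi-hydrogenation delivers both hydrogens to one face of the alkyne on the poisoned palladium surface, which sets the Z geometry that holds the hydroxyl next to C4'–H, and the chromone C2=C3 bond should not be reduced.

Step 6
Reactants: 8 3-{3-[(1Z)-3-hydroxy-3-methylbut-1-en-1-yl]-2-methoxyphenyl}-7-methoxy-4H-chromen-4-one
Product: 9 7-methoxy-3-(5-methoxy-2,2-dimethyl-2H-chromen-6-yl)-4H-chromen-4-one
Conditions: Pd(OAc)2 (10 mol %), PhI(OAc)2 (1.5 equiv), Li2CO3 (1.5 equiv), C6F6, 100 °C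
Reagents that add atoms: none
Why: Proposed new method: the tertiary alkoxide of 8 binds divalent palladium and directs concerted metalation–deprotonation of C4'–H of ring B to a seven-membered oxapalladacycle held flat by the Z-alkene, PhI(OAc)2 oxidises this to tetravalent palladium, and C(aryl)–O reductive elimination forms the O1–C8a bond. The closest known reaction type is the hydroxyl-directed Pd(OAc)2/PhI(OAc)2 C–H activation/C–O cyclisation of homobenzylic tertiary alcohols to dihydrobenzofurans, supported by the carboxylate-directed lactonisation of biaryl-2-carboxylic acids, which passes through a palladacycle of the same size. The six-membered 2H-pyran ring closes by C–O reductive elimination with extrusion of palladium from the seven-membered metallacycle, and no stereocentre is formed. The step needs site selectivity between the two positions ortho to the side chain, and the substrate secures it because C2' carries the methoxy group, so C4'–H is the only C–H bond the cis-held alkoxide can reach. The carbinol carbon bears no hydrogen, so oxidation to a ketone cannot compete, and Li2CO3 keeps the medium free of the acid that would ionise the allylic alcohol.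

Compound list
1 | paeonol, 1-(2-hydroxy-4-methoxyphenyl)ethan-1-one | CC(=O)c1ccc(OC)cc1O | starting material
2 | (2E)-3-(dimethylamino)-1-(2-hydroxy-4-methoxyphenyl)prop-2-en-1-one | CN(C)/C=C/C(=O)c1ccc(OC)cc1O | intermediate
3 | 3-iodo-7-methoxy-4H-chromen-4-one | COc1ccc2c(=O)c(I)coc2c1 | intermediate
4 | (3-bromo-2-methoxyphenyl)boronic acid | COc1c(Br)cccc1B(O)O | starting material
5 | 3-(3-bromo-2-methoxyphenyl)-7-methoxy-4H-chromen-4-one | COc1ccc2c(=O)c(-c3cccc(Br)c3OC)coc2c1 | intermediate
6 | 2-methylbut-3-yn-2-ol | CC(C)(O)C#C | starting material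
7 | 3-[3-(3-hydroxy-3-methylbut-1-yn-1-yl)-2-methoxyphenyl]-7-methoxy-4H-chromen-4-one | COc1ccc2c(=O)c(-c3cccc(C#CC(C)(C)O)c3OC)coc2c1 | intermediate
8 | 3-{3-[(1Z)-3-hydroxy-3-methylbut-1-en-1-yl]-2-methoxyphenyl}-7-methoxy-4H-chromen-4-one | COc1ccc2c(=O)c(-c3cccc(/C=C\C(C)(C)O)c3OC)coc2c1 | intermediate
9 | 7-methoxy-3-(5-methoxy-2,2-dimethyl-2H-chromen-6-yl)-4H-chromen-4-one | COc1ccc2c(=O)c(-c3ccc4c(c3OC)C=CC(C)(C)O4)coc2c1 | target

Total step count: 6
Longest linear sequence: 6 steps (1 → 2 → 3 → 5 → 7 → 8 → 9)

Steps most likely to fail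

Step 6 (proposed new method). Cyclopalladation through a seven-membered ring with a weakly binding alkoxide may be slower than three competing processes: palladium-mediated acetoxylation of the electron-rich Z-styrene double bond, Z-to-E isomerisation that removes the hydroxyl from reach of C4'–H, and ionisation or dehydration of the tertiary allylic alcohol. The electron-rich chromene product may also be oxidised further. The fallback uses known chemistry, sets out from 3 and 6 and returns at 9; it closes the same O–C(aryl) bond by palladium-catalysed intramolecular etherification of an aryl bromide on a ring B fragment. 2,5-Dibromoanisole would be deprotonated between the methoxy group and the neighbouring bromine with LiN(iPr)2 in THF at −78 °C and quenched with I2 to give 1,4-dibromo-2-iodo-3-methoxybenzene F1. Sonogashira coupling with 6 at the C–I bond (PdCl2(PPh3)2, CuI, Et3N, rt) should give 4-(3,6-dibromo-2-methoxyphenyl)-2-methylbut-3-yn-2-ol F2. Semi-hydrogenation as in step 5 should give (3Z)-4-(3,6-dibromo-2-methoxyphenyl)-2-methylbut-3-en-2-ol F3. Pd(OAc)2, 2-(di-tert-butylphosphino)-1,1'-binaphthyl and Cs2CO3 in toluene at 80 °C should close the pyran ring at the only bromine the alkoxide can reach, giving 6-bromo-5-methoxy-2,2-dimethyl-2H-chromene F4. Miyaura borylation (B2pin2, Pd(dppf)Cl2, KOAc, dioxane, 90 °C) should give 2-(5-methoxy-2,2-dimethyl-2H-chromen-6-yl)-4,4,5,5-tetramethyl-1,3,2-dioxaborolane F5, and Suzuki coupling of F5 with 3 under the conditions of step 3 should give 9.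

Step 5. Hydrogen uptake may not stop at the alkene (over-reduction to the saturated chain), the hindered ortho-substituted alkyne may reduce sluggishly, and the Z-alkene may drift to E on the catalyst. The fallback sets out from 5 and returns at 8, and makes the alkene by C–C coupling and then corrects its geometry with light. Heck reaction of 5 with 2-methylbut-3-en-2-ol (Pd(OAc)2, P(o-tol)3, Et3N, DMF, 100 °C) should give 3-{3-[(1E)-3-hydroxy-3-methylbut-1-en-1-yl]-2-methoxyphenyl}-7-methoxy-4H-chromen-4-one F6. Triplet energy transfer from Ir(ppy)3 under blue light in MeCN at rt should then drive F6 to 8, because the Z isomer is twisted out of conjugation by allylic strain and is excited less readily than the E isomer.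

Step 3. Oxidative addition into the C–Br bond of 4 or 5 may compete and lead to oligomers, the ortho-methoxy boronic acid may protodeboronate, and aqueous base may open the chromone ring. The fallback sets out from 3 and returns at 7, and uses a boron partner that carries no halogen. Sonogashira coupling of 1-bromo-3-iodo-2-methoxybenzene with 6 at the C–I bond (PdCl2(PPh3)2, CuI, Et3N, rt) should give 4-(3-bromo-2-methoxyphenyl)-2-methylbut-3-yn-2-ol F7. Miyaura borylation (B2pin2, Pd(dppf)Cl2, KOAc, dioxane, 90 °C) should give 4-[2-methoxy-3-(4,4,5,5-tetramethyl-1,3,2-dioxaborolan-2-yl)phenyl]-2-methylbut-3-yn-2-ol F8, and Suzuki coupling of F8 with 3 (Pd(PPh3)4, Na2CO3, DME/H2O, 80 °C) should give 7.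

Further compounds
F1 | step 6 | 1,4-dibromo-2-iodo-3-methoxybenzene | COc1c(Br)ccc(Br)c1I
F2 | step 6 | 4-(3,6-dibromo-2-methoxyphenyl)-2-methylbut-3-yn-2-ol | COc1c(Br)ccc(Br)c1C#CC(C)(C)O
F3 | step 6 | (3Z)-4-(3,6-dibromo-2-methoxyphenyl)-2-methylbut-3-en-2-ol | COc1c(Br)ccc(Br)c1/C=C\C(C)(C)O
F4 | step 6 | 6-bromo-5-methoxy-2,2-dimethyl-2H-chromene | COc1c(Br)ccc2c1C=CC(C)(C)O2
F5 | step 6 | 2-(5-methoxy-2,2-dimethyl-2H-chromen-6-yl)-4,4,5,5-tetramethyl-1,3,2-dioxaborolane | COc1c(B3OC(C)(C)C(C)(C)O3)ccc2c1C=CC(C)(C)O2
F6 | step 5 | 3-{3-[(1E)-3-hydroxy-3-methylbut-1-en-1-yl]-2-methoxyphenyl}-7-methoxy-4H-chromen-4-one | COc1ccc2c(=O)c(-c3cccc(/C=C/C(C)(C)O)c3OC)coc2c1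
F7 | step 3 | 4-(3-bromo-2-methoxyphenyl)-2-methylbut-3-yn-2-ol | COc1c(Br)cccc1C#CC(C)(C)O
F8 | step 3 | 4-[2-methoxy-3-(4,4,5,5-tetramethyl-1,3,2-dioxaborolan-2-yl)phenyl]-2-methylbut-3-yn-2-ol | COc1c(B2OC(C)(C)C(C)(C)O2)cccc1C#CC(C)(C)O
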